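**Retrosynthetic overview**

1. Target 23 ⇐ tetralin ester 21 by ester hydrolysis and hydrogenolysis of three benzyl ethers.
2. 21 ⇐ β-keto acetal 17 + β-keto ester 18, cutting C4a–C5 and C7–C8. This rests on ring B (C1–C4, C4a, C8a) being a 1,4-trans p-menthane in which C4a can be a ketone carbon and C8a its α-carbon, and on ring A (C4a, C5–C8, C8a) being a 3-alkoxysalicylate whose C5–C6–C7 unit is a 4-alkoxyacetoacetate.
3. 17 ⇐ ketone 16 (dimethoxymethylation at C8a) ⇐ alkene 12 (C11 by catalyst-controlled hydroboration) ⇐ allyl chloride 10 + bromide 5 (C12–C13 by copper-catalysed coupling).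
4. 10 ⇐ (R)-carvone 6, which supplies ring B with C1 and C4; 5 ⇐ (R)-3-bromo-2-methylpropan-1-ol 1, which supplies C15, after a one-carbon homologation.
5. Ring order: ring B comes from the chiral pool; ring A is closed last.

Key step: step 12

**Remarks and assumptions**

- Numbering: ring B = C1 (side chain), C2, C3, C4 (methyl), C4a, C8a; ring A = C4a, C5, C6, C7, C8, C8a; side chain C11 (on C1) to C16; the hydroxymethyl carbon on C11 is called C17 here. The target is (1S,4R,11S,15S).
- Assumption: the antipode of DTBM-SEGPHOS that delivers 11S in step 8 is to be assigned in a first trial with both commercial antipodes.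
- The C8a centre of 17 and the C4a and C5 centres of 20 disappear on aromatisation, so their configuration is immaterial.

**Route**

Step 1
Reactants: 1 (R)-3-bromo-2-methylpropan-1-ol
Product: 2 (R)-[(3-bromo-2-methylpropoxy)methyl]benzene
Conditions: benzyl 2,2,2-trichloroacetimidate, TfOH (cat.), CH2Cl2/cyclohexane, 0 °C → rt
Reagents that add atoms: benzyl 2,2,2-trichloroacetimidate, ClC(Cl)(Cl)C(=N)OCc1ccccc1
Why: Acid-catalysed imidate O-benzylation forms no alkoxide, so oxetane closure and loss of HBr are avoided and the stereocentre is untouched.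

Step 2
Reactants: 2 (R)-[(3-bromo-2-methylpropoxy)methyl]benzene
Product: 4 (S)-4-(benzyloxy)-3-methylbutan-1-ol, via Grignard reagent 3 (not isolated)
Conditions: Mg, THF, 40 °C; (CH2O)n, 0 °C → reflux; dil. HCl
Reagents that add atoms: formaldehyde (as paraformaldehyde), C=O
Why: Grignard addition to formaldehyde extends the bromide end by the one carbon that the C13–C16 unit needs, and the stereocentre lies β to the metal-bearing carbon and is not affected.

Step 3
Reactants: 4 (S)-4-(benzyloxy)-3-methylbutan-1-ol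
Product: 5 (S)-[(4-bromo-2-methylbutoxy)methyl]benzene
Conditions: CBr4, PPh3, CH2Cl2, 0 °C
Reagents that add atoms: carbon tetrabromide, BrC(Br)(Br)Br
Why: Appel bromination of a primary alcohol under neutral conditions, with SN2 displacement at a non-stereogenic carbon.

Step 4
Reactants: 6 (R)-carvone
Product: 8 (2R,5R)-2-methyl-5-(prop-1-en-2-yl)cyclohexan-1-one, via lithium enolate 7 (not isolated)
Conditions: LiBH(s-Bu)3, THF, −78 °C; H2O; then NaOMe (cat.), MeOH, rt
Reagents that add atoms: none
Why: The hindered borohydride reduces the β-unsubstituted cyclohexenone in conjugate fashion and leaves the isolated isopropenyl group alone, and protonation followed by methoxide equilibration places the methyl group α to the ketone (C4) equatorial, trans to the C1 substituent inherited from carvone.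

Step 5
Reactants: 8 (2R,5R)-2-methyl-5-(prop-1-en-2-yl)cyclohexan-1-one
Product: 9 (6R,9R)-6-methyl-9-(prop-1-en-2-yl)-1,4-dioxaspiro[4.5]decane
Conditions: (TMSOCH2)2, TMSOTf (cat.), CH2Cl2, −78 → −20 °C; pyridine quench
Reagents that add atoms: 1,2-bis(trimethylsilyloxy)ethane, C[Si](C)(C)OCCO[Si](C)(C)C
Why: Silyl-transfer ketalisation under aprotic, low-temperature conditions should protect the ketone without epimerising C4 or isomerising the isopropenyl group.

Step 6
Reactants: 9 (6R,9R)-6-methyl-9-(prop-1-en-2-yl)-1,4-dioxaspiro[4.5]decane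
Product: 10 (6R,9R)-9-(3-chloroprop-1-en-2-yl)-6-methyl-1,4-dioxaspiro[4.5]decane
Conditions: Ca(OCl)2, CO2 (s), CH2Cl2/H2O, 0 °C
Reagents that add atoms: calcium hypochlorite, [Ca+2].[O-]Cl.[O-]Cl
Why: Ene-type allylic chlorination by HOCl puts chlorine on the terminal alkene carbon and removes a proton from the methyl group, as with other isopropenyl terpenes, and so gives the 2-substituted allyl chloride.

Step 7
Reactants: 5 (S)-[(4-bromo-2-methylbutoxy)methyl]benzene; 10 (6R,9R)-9-(3-chloroprop-1-en-2-yl)-6-methyl-1,4-dioxaspiro[4.5]decane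
Product: 12 (6R,9R)-9-[(6S)-7-(benzyloxy)-6-methylhept-1-en-2-yl]-6-methyl-1,4-dioxaspiro[4.5]decane, via Grignard reagent 11 (not isolated)
Conditions: 5, Mg, THF, 40 °C; then 10, Li2CuCl4 (3 mol%), THF, −20 °C → rt
Reagents that add atoms: none
Why: Copper-catalysed coupling of a primary alkyl Grignard reagent with an allylic chloride forms C12–C13, and because the allyl unit is symmetric about C11, SN2 and SN2′ attack give the same product.

Step 8
Reactants: 12 (6R,9R)-9-[(6S)-7-(benzyloxy)-6-methylhept-1-en-2-yl]-6-methyl-1,4-dioxaspiro[4.5]decane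
Product: 14 (2S,6S)-7-(benzyloxy)-6-methyl-2-[(6R,9R)-6-methyl-1,4-dioxaspiro[4.5]decan-9-yl]heptan-1-ol, via pinacol boronate 13 (not isolated)
Conditions: CuCl (5 mol%), DTBM-SEGPHOS (5.5 mol%, antipode matched to 11S), KOtBu (10 mol%), HBpin, THF, rt; then NaOH, H2O2, THF/H2O, 0 °C
Reagents that add atoms: pinacolborane (boron of 13), [H]B1OC(C)(C)C(C)(C)O1; hydrogen peroxide (oxygen of 14), OO
Why: Copper hydride-catalysed enantioselective anti-Markovnikov hydroboration of an unactivated 1,1-disubstituted alkene places copper on the terminal carbon and hydrogen on C11 from the face chosen by the bulky bisphosphine, which tells the secondary ring carbon from the primary chain carbon, so C11 (S) is set by the catalyst and the oxidation of the primary C–B bond does not touch it.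

Step 9
Reactants: 14 (2S,6S)-7-(benzyloxy)-6-methyl-2-[(6R,9R)-6-methyl-1,4-dioxaspiro[4.5]decan-9-yl]heptan-1-ol
Product: 15 (6R,9R)-9-[(2S,6S)-1,7-bis(benzyloxy)-6-methylheptan-2-yl]-6-methyl-1,4-dioxaspiro[4.5]decane
Conditions: NaH, BnBr, Bu4NI (cat.), THF/DMF, 0 °C → rt
Reagents that add atoms: benzyl bromide, BrCc1ccccc1
Why: Williamson etherification of the primary alcohol gives both side-chain hydroxyls the same protecting group, which the last step removes together with the aryl benzyl ether.

Step 10
Reactants: 15 (6R,9R)-9-[(2S,6S)-1,7-bis(benzyloxy)-6-methylheptan-2-yl]-6-methyl-1,4-dioxaspiro[4.5]decane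
Product: 16 (2R,5R)-5-[(2S,6S)-1,7-bis(benzyloxy)-6-methylheptan-2-yl]-2-methylcyclohexan-1-one
Conditions: 2 M HCl, THF, rt
Reagents that add atoms: water, O
Why: Acid hydrolysis of the dioxolane frees the C4a ketone, the benzyl ethers are stable, and the acid re-equilibrates any C4 epimer to the equatorial trans isomer.

Step 11
Reactants: 16 (2R,5R)-5-[(2S,6S)-1,7-bis(benzyloxy)-6-methylheptan-2-yl]-2-methylcyclohexan-1-one
Product: 17 (2R,5S,6R)-5-[(2S,6S)-1,7-bis(benzyloxy)-6-methylheptan-2-yl]-6-(dimethoxymethyl)-2-methylcyclohexan-1-one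
Conditions: HC(OMe)3, BF3·OEt2, CH2Cl2, −30 °C; then 16, i-Pr2NEt, −78 → 0 °C
Reagents that add atoms: trimethyl orthoformate, COC(OC)OC
Why: Dialkoxycarbenium alkylation of a ketone: the BF3-complexed ketone is deprotonated by the hindered amine at its only α-methylene (C8a) and the enol derivative is captured by the dimethoxycarbenium ion anti to the C1 substituent, which gives the β-keto acetal directly at the aldehyde oxidation level.

Step 12
Reactants: 17 (2R,5S,6R)-5-[(2S,6S)-1,7-bis(benzyloxy)-6-methylheptan-2-yl]-6-(dimethoxymethyl)-2-methylcyclohexan-1-one; 18 ethyl 4-(benzyloxy)-3-oxobutanoate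
Product: 21 ethyl (5R,8S)-4-(benzyloxy)-8-[(2S,6S)-1,7-bis(benzyloxy)-6-methylheptan-2-yl]-3-hydroxy-5-methyl-5,6,7,8-tetrahydronaphthalene-2-carboxylate, via dianion 19 (not isolated), via aldol adduct 20 (not isolated)
Conditions: 18 (2.5 equiv), NaH, THF, 0 °C; n-BuLi, −78 → −20 °C; anhydrous CeCl3, −78 °C; 17, −78 → −40 °C; then 3 M HCl, THF, 0 → 45 °C, same flask
Reagents that add atoms: none
Why: Deprotonation of 18 with NaH and then n-BuLi gives the 2,4-dianion 19, whose terminal α-benzyloxy carbon (C5) is the more nucleophilic site and, tempered by CeCl3, adds to the C4a ketone of 17 (acetoacetate dianion aldol addition) to give adduct 20 and so forms C4a–C5. Aqueous acid then unmasks the C8 aldehyde from its acetal, the enolised β-keto ester carbon C7 condenses with it and closes ring A by a 6-(enolendo)-exo-trig intramolecular Knoevenagel condensation that forms C7–C8, and loss of the C4a hydroxyl toward C5 (E1cB through the C6 enol) followed by dienone–phenol tautomerisation completes the aromatisation. The closest known reaction type is the salicylate synthesis from acetoacetate dianions and β-keto acetals, which is regiocomplementary to the TiCl4-mediated [3+3] cyclisation of 1,3-bis(silyloxy)dienes. No new stereocentre persists: the C4a, C5 and C8a centres vanish on aromatisation, while C1, C4, C11 and C15 are carried through and C1 and C4 become non-epimerisable benzylic centres. The step needs regioselectivity (C5 to C4a, C7 to C8), secured because the acetal is inert to the dianion so that only the ketone is electrophilic in the basic stage and only C7 is nucleophilic in the acidic stage, and it needs addition to win over enolisation, which the low temperature and the cerium counter-ion favour. The C4 configuration should be kept because its methyl group already sits in the favoured equatorial position and because water is lost toward the carbonyl-activated C5–H and not through a C4a cation toward C4.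

Step 13
Reactants: 21 ethyl (5R,8S)-4-(benzyloxy)-8-[(2S,6S)-1,7-bis(benzyloxy)-6-methylheptan-2-yl]-3-hydroxy-5-methyl-5,6,7,8-tetrahydronaphthalene-2-carboxylate
Product: 22 (5R,8S)-4-(benzyloxy)-8-[(2S,6S)-1,7-bis(benzyloxy)-6-methylheptan-2-yl]-3-hydroxy-5-methyl-5,6,7,8-tetrahydronaphthalene-2-carboxylic acid
Conditions: LiOH, THF/MeOH/H2O, 55 °C; then 1 M HCl
Reagents that add atoms: lithium hydroxide, [Li+].[OH-]
Why: Saponification of the salicylate ester is done while the catechol is still mono-benzylated, so that no free catechol meets aqueous base and air.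

Step 14
Reactants: 22 (5R,8S)-4-(benzyloxy)-8-[(2S,6S)-1,7-bis(benzyloxy)-6-methylheptan-2-yl]-3-hydroxy-5-methyl-5,6,7,8-tetrahydronaphthalene-2-carboxylic acid
Product: 23 (5R,8S)-8-[(2S,6S)-1,7-dihydroxy-6-methylheptan-2-yl]-3,4-dihydroxy-5-methyl-5,6,7,8-tetrahydronaphthalene-2-carboxylic acid (CNP0255074.1)
Conditions: H2 (1 atm), Pd/C (10 wt%), EtOAc/MeOH, rt
Reagents that add atoms: none
Why: Hydrogenolysis over palladium on carbon cleaves the aryl and the two alkyl benzyl ethers under neutral conditions and leaves the arene, the acid and the four stereocentres untouched.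

**Compound list**

1 | (R)-3-bromo-2-methylpropan-1-ol | C[C@H](CO)CBr | starting material
2 | (R)-[(3-bromo-2-methylpropoxy)methyl]benzene | C[C@H](COCc1ccccc1)CBr | intermediate
3 | [(R)-3-(benzyloxy)-2-methylpropyl]magnesium bromide | C[C@H](COCc1ccccc1)C[Mg]Br | intermediate
4 | (S)-4-(benzyloxy)-3-methylbutan-1-ol | C[C@H](COCc1ccccc1)CCO | intermediate
5 | (S)-[(4-bromo-2-methylbutoxy)methyl]benzene | C[C@H](COCc1ccccc1)CCBr | intermediate
6 | (R)-carvone | CC1=CC[C@H](CC1=O)C(C)=C | starting material
7 | lithium (5R)-2-methyl-5-(prop-1-en-2-yl)cyclohex-1-en-1-olate | CC1=C([O-])C[C@H](C(C)=C)CC1.[Li+] | intermediate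
8 | (2R,5R)-2-methyl-5-(prop-1-en-2-yl)cyclohexan-1-one | CC(=C)[C@@H]1CC[C@@H](C)C(=O)C1 | intermediate
9 | (6R,9R)-6-methyl-9-(prop-1-en-2-yl)-1,4-dioxaspiro[4.5]decane | CC(=C)[C@@H]1CC[C@@H](C)C2(OCCO2)C1 | intermediate
10 | (6R,9R)-9-(3-chloroprop-1-en-2-yl)-6-methyl-1,4-dioxaspiro[4.5]decane | ClCC(=C)[C@@H]1CC[C@@H](C)C2(OCCO2)C1 | intermediate
11 | [(S)-4-(benzyloxy)-3-methylbutyl]magnesium bromide | C[C@H](COCc1ccccc1)CC[Mg]Br | intermediate
12 | (6R,9R)-9-[(6S)-7-(benzyloxy)-6-methylhept-1-en-2-yl]-6-methyl-1,4-dioxaspiro[4.5]decane | C[C@H](COCc1ccccc1)CCCC(=C)[C@@H]1CC[C@@H](C)C2(OCCO2)C1 | intermediate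
13 | 2-{(2S,6S)-7-(benzyloxy)-6-methyl-2-[(6R,9R)-6-methyl-1,4-dioxaspiro[4.5]decan-9-yl]heptyl}-4,4,5,5-tetramethyl-1,3,2-dioxaborolane | C[C@H](COCc1ccccc1)CCC[C@H](CB2OC(C)(C)C(C)(C)O2)[C@@H]1CC[C@@H](C)C3(OCCO3)C1 | intermediate
14 | (2S,6S)-7-(benzyloxy)-6-methyl-2-[(6R,9R)-6-methyl-1,4-dioxaspiro[4.5]decan-9-yl]heptan-1-ol | C[C@H](COCc1ccccc1)CCC[C@H](CO)[C@@H]1CC[C@@H](C)C2(OCCO2)C1 | intermediate
15 | (6R,9R)-9-[(2S,6S)-1,7-bis(benzyloxy)-6-methylheptan-2-yl]-6-methyl-1,4-dioxaspiro[4.5]decane | C[C@H](COCc1ccccc1)CCC[C@H](COCc1ccccc1)[C@@H]1CC[C@@H](C)C2(OCCO2)C1 | intermediate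
16 | (2R,5R)-5-[(2S,6S)-1,7-bis(benzyloxy)-6-methylheptan-2-yl]-2-methylcyclohexan-1-one | C[C@H](COCc1ccccc1)CCC[C@H](COCc1ccccc1)[C@@H]1CC[C@@H](C)C(=O)C1 | intermediate
17 | (2R,5S,6R)-5-[(2S,6S)-1,7-bis(benzyloxy)-6-methylheptan-2-yl]-6-(dimethoxymethyl)-2-methylcyclohexan-1-one (all-equatorial β-keto acetal) | C[C@H](COCc1ccccc1)CCC[C@H](COCc1ccccc1)[C@@H]1CC[C@@H](C)C(=O)[C@H]1C(OC)OC | intermediate
18 | ethyl 4-(benzyloxy)-3-oxobutanoate | CCOC(=O)CC(=O)COCc1ccccc1 | starting material
19 | sodium lithium 2,4-dianion of ethyl 4-(benzyloxy)-3-oxobutanoate | CCOC(=O)[CH-]C(=O)[CH-]OCc1ccccc1.[Na+].[Li+] | intermediate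
20 | aldol adduct: ethyl 4-(benzyloxy)-4-[1-hydroxy-2-(dimethoxymethyl)-6-methyl-3-((2S,6S)-1,7-bis(benzyloxy)-6-methylheptan-2-yl)cyclohexyl]-3-oxobutanoate, ring centres C1, C4, C8a as in 17, C4a and C5 undefined | C[C@H](COCc1ccccc1)CCC[C@H](COCc1ccccc1)[C@@H]1CC[C@@H](C)C(O)(C(OCc2ccccc2)C(=O)CC(=O)OCC)[C@H]1C(OC)OC | intermediate
21 | ethyl (5R,8S)-4-(benzyloxy)-8-[(2S,6S)-1,7-bis(benzyloxy)-6-methylheptan-2-yl]-3-hydroxy-5-methyl-5,6,7,8-tetrahydronaphthalene-2-carboxylate | C[C@H](COCc1ccccc1)CCC[C@H](COCc1ccccc1)[C@@H]1CC[C@@H](C)c2c1cc(C(=O)OCC)c(O)c2OCc1ccccc1 | intermediate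
22 | (5R,8S)-4-(benzyloxy)-8-[(2S,6S)-1,7-bis(benzyloxy)-6-methylheptan-2-yl]-3-hydroxy-5-methyl-5,6,7,8-tetrahydronaphthalene-2-carboxylic acid | C[C@H](COCc1ccccc1)CCC[C@H](COCc1ccccc1)[C@@H]1CC[C@@H](C)c2c1cc(C(=O)O)c(O)c2OCc1ccccc1 | intermediate
23 | (5R,8S)-8-[(2S,6S)-1,7-dihydroxy-6-methylheptan-2-yl]-3,4-dihydroxy-5-methyl-5,6,7,8-tetrahydronaphthalene-2-carboxylic acid | C[C@H](CO)CCC[C@H](CO)[C@@H]1CC[C@@H](C)c2c1cc(C(=O)O)c(O)c2O | target

**Step count**

Total: 14 steps. Longest linear sequence: 11 steps (steps 4–14 from (R)-carvone; also 11 from 1 through steps 1–3 and 7–14).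

**The three steps most likely to fail**

1. Step 12. The basic dianion may deprotonate the doubly α-branched ketone instead of adding to it. The enolate can then expel methoxide, and the resulting alkoxymethylene ketone would take up C5 at C8 and reverse the regiochemistry. The tertiary alkoxide may also close onto the ester, and loss of water through a C4a cation would erode the C4 configuration. The fallback inverts the order of bond formation so that the hindered ketone is attacked only intramolecularly. It sets out from 17: the titanium enolate of 18 (TiCl4, Et3N, CH2Cl2, −78 → 0 °C), nucleophilic only at C7, is alkylated by the TiCl4-activated acetal and loses methanol to give the alkylidene β-keto ester F1 (C7–C8 formed first). TsOH in toluene at 80 °C then closes C5 onto the C4a ketone by a six-membered intramolecular aldol condensation, and dehydration and tautomerisation aromatise the ring. The fallback comes back to the route at 21.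

2. Step 8. The facial selectivity at C11 may be poor, because the catalyst must tell a secondary ring carbon from a long primary chain and the C1 centre gives little bias of its own. The fallback replaces catalyst control by separation. It sets out from 12: 9-BBN in THF gives the B-alkyl-9-borabicyclononane adduct F2, and NaOH/H2O2 gives the C11-epimeric alcohol mixture F3. Burkholderia cepacia lipase with vinyl acetate in t-BuOMe then acylates one C11 epimer of this β-branched primary alcohol selectively. Written for the case in which the 11S epimer reacts, the acetate F4 is separated and cleaved with K2CO3 in MeOH; in the opposite case the unreacted alcohol is taken on. The fallback comes back to the route at 14.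

3. Step 11. The ketone may be substituted at the wrong α-carbon or twice, and the β-keto acetal may lose methanol to the methoxymethylene ketone on work-up or on silica. The fallback fixes the regiochemistry with a preformed enol derivative. It sets out from 16: LiN(i-Pr)2 and TMSCl in THF at −78 °C give the kinetic trimethylsilyl enol ether F5 (C4a=C8a), and its Mukaiyama-type reaction with HC(OMe)3 and catalytic TMSOTf in CH2Cl2 at −78 °C gives the β-keto acetal. The fallback comes back to the route at 17.

**Further compounds**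

F1 | step 12 | ethyl 4-(benzyloxy)-2-{[(1R,2S,4R)-2-((2S,6S)-1,7-bis(benzyloxy)-6-methylheptan-2-yl)-4-methyl-3... oxocyclohexyl]methylidene}-3-oxobutanoate, i.e. the C8=C7 alkylidene β-keto ester of 17, ring centres as in 17, alkene geometry undefined | C[C@H](COCc1ccccc1)CCC[C@H](COCc1ccccc1)[C@@H]1CC[C@@H](C)C(=O)[C@H]1C=C(C(=O)OCC)C(=O)COCc1ccccc1
F2 | step 8 | 9-{7-(benzyloxy)-6-methyl-2-[(6R,9R)-6-methyl-1,4-dioxaspiro[4.5]decan-9-yl]heptyl}-9-borabicyclo[3.3.1]nonane, (6S) in the chain, C11 epimer mixture | C[C@H](COCc1ccccc1)CCCC(CB2C3CCCC2CCC3)[C@@H]1CC[C@@H](C)C4(OCCO4)C1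
F3 | step 8 | (6S)-7-(benzyloxy)-6-methyl-2-[(6R,9R)-6-methyl-1,4-dioxaspiro[4.5]decan-9-yl]heptan-1-ol, C11 epimer mixture | C[C@H](COCc1ccccc1)CCCC(CO)[C@@H]1CC[C@@H](C)C2(OCCO2)C1
F4 | step 8 | (2S,6S)-7-(benzyloxy)-6-methyl-2-[(6R,9R)-6-methyl-1,4-dioxaspiro[4.5]decan-9-yl]heptyl acetate | C[C@H](COCc1ccccc1)CCC[C@H](COC(C)=O)[C@@H]1CC[C@@H](C)C2(OCCO2)C1
F5 | step 11 | {[(3S,6R)-3-((2S,6S)-1,7-bis(benzyloxy)-6-methylheptan-2-yl)-6-methylcyclohex-1-en-1-yl]oxy}trimethylsilane | C[C@H](COCc1ccccc1)CCC[C@H](COCc1ccccc1)[C@@H]1CC[C@@H](C)C(O[Si](C)(C)C)=C1
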